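**Strategy.** Ring A, the cross-conjugated 4-alkyl-4-methoxycyclohexa-2,5-dienone, is cut at the two bonds that flank the CH=C(OMe) unit of its vinylogous ester: CH to the carbonyl carbon and C(OMe) to the quaternary C(OMe)(alkyl) carbon. The key step exploits the fact that this O=C–CH=C(OMe) array has the polarity of an ynol ether: nickel-catalysed insertion of methoxyacetylene into the acyl–C(sp3) bond of a 2-allyl-4-methoxycyclobut-2-enone makes both bonds at once, with the quaternary centre and both side-chain stereocentres already in place. The cyclobutenone comes from a squarate by a copper-catalysed aldol (two stereocentres), a chelation-controlled reduction (the third) and a carbonyl transposition.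

Key step: step 9

Remark: the ligand antipode in step 3 is assigned by analogy with the pyruvate chelate model and is the least certain assignment in the route; the ring carbinol configuration in 11 and 12 is left uncontrolled because step 7 destroys that centre.

Step 1
Reactants: 1 diisopropyl squarate; 2 allylmagnesium bromide
Product: 4 3-(propan-2-yloxy)-4-(prop-2-en-1-yl)cyclobut-3-ene-1,2-dione, via allyl carbinol 3 (not isolated)
Conditions: THF, −78 °C; then 12 M HCl, CH2Cl2, 20 °C
Reagents that add atoms: none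
Why: Grignard 1,2-addition to one squarate carbonyl, then acid-induced allylic transposition with loss of isopropanol, is the standard route to 3-alkyl-4-alkoxycyclobutenediones and should leave the allyl group unconjugated under brief acid treatment.

Step 2
Reactants: 5 1-(3,4-dimethoxyphenyl)propan-1-one
Product: 7 [(Z)-1-(3,4-dimethoxyphenyl)prop-1-en-1-yl]oxy(trimethyl)silane, via lithium enolate 6 (not isolated)
Conditions: LiN(i-Pr)2, THF, −78 °C; then TMSCl, −78 to 0 °C
Reagents that add atoms: chlorotrimethylsilane, C[Si](C)(C)Cl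
Why: Kinetic deprotonation of an aryl ethyl ketone should give the (Z)-enolate, which TMSCl traps on oxygen (silyl enol ether formation).

Step 3
Reactants: 4 3-(propan-2-yloxy)-4-(prop-2-en-1-yl)cyclobut-3-ene-1,2-dione; 7 [(Z)-1-(3,4-dimethoxyphenyl)prop-1-en-1-yl]oxy(trimethyl)silane
Product: 9 (4R)-4-[(2S)-1-(3,4-dimethoxyphenyl)-1-oxopropan-2-yl]-4-hydroxy-3-(propan-2-yloxy)-2-(prop-2-en-1-yl)cyclobut-2-en-1-one, via silyl ether 8 (not isolated)
Conditions: Cu(OTf)2 (10 mol %), (S,S)-t-Bu-box [2,2'-(propane-2,2-diyl)bis((4S)-4-tert-butyl-4,5-dihydrooxazole)] (11 mol %), THF, −78 °C; then 1 M HCl, THF, 0 °C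
Reagents that add atoms: none
Why: Mukaiyama aldol in its copper bis(oxazoline) form: the vicinal dione should chelate divalent copper through both carbonyl oxygens as pyruvates and 2,3-diketones do, the enolsilane should attack the more electrophilic carbonyl (next to C–O-i-Pr, not the vinylogous-ester one) through an open, syn-selective transition state while the tert-butyl groups screen one face, so the catalyst sets both the ring carbinol carbon (4R) and the methyl-bearing carbon (2S).

Step 4
Reactants: 9 (4R)-4-[(2S)-1-(3,4-dimethoxyphenyl)-1-oxopropan-2-yl]-4-hydroxy-3-(propan-2-yloxy)-2-(prop-2-en-1-yl)cyclobut-2-en-1-one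
Product: 10 (4R)-4-[(2S)-1-(3,4-dimethoxyphenyl)-1-oxopropan-2-yl]-4-methoxy-3-(propan-2-yloxy)-2-(prop-2-en-1-yl)cyclobut-2-en-1-one
Conditions: MeI (excess), Ag2O, CaSO4, 20 °C, dark
Reagents that add atoms: iodomethane, CI
Why: Purdie methylation should etherify the fairly acidic tertiary α-ketol hydroxyl under nearly neutral conditions that do not promote retro-aldol cleavage or epimerise the ketone α-carbon.

Step 5
Reactants: 10 (4R)-4-[(2S)-1-(3,4-dimethoxyphenyl)-1-oxopropan-2-yl]-4-methoxy-3-(propan-2-yloxy)-2-(prop-2-en-1-yl)cyclobut-2-en-1-one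
Product: 11 (4S)-4-[(1R,2R)-1-(3,4-dimethoxyphenyl)-1-hydroxypropan-2-yl]-4-methoxy-3-(propan-2-yloxy)-2-(prop-2-en-1-yl)cyclobut-2-en-1-ol (both C1 epimers)
Conditions: Zn(BH4)2 (excess), Et2O, −30 to 20 °C; aq NaHCO3
Reagents that add atoms: none
Why: Chelation-controlled hydride reduction (Cram-chelate model): zinc should bridge the aryl ketone oxygen and the ring methoxy oxygen so that hydride arrives anti to the methyl group and gives the 1,2-syn (1R) carbinol, while the strained ring carbonyl is reduced 1,2 to an allylic alcohol of irrelevant configuration.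

Step 6
Reactants: 11 (4S)-4-[(1R,2R)-1-(3,4-dimethoxyphenyl)-1-hydroxypropan-2-yl]-4-methoxy-3-(propan-2-yloxy)-2-(prop-2-en-1-yl)cyclobut-2-en-1-ol
Product: 12 (1R,2R)-2-[(1S)-4-acetoxy-1-methoxy-2-(propan-2-yloxy)-3-(prop-2-en-1-yl)cyclobut-2-en-1-yl]-1-(3,4-dimethoxyphenyl)propyl acetate (both C4 epimers of the ring)
Conditions: Ac2O, pyridine, DMAP (cat.), CH2Cl2, 0 to 20 °C
Reagents that add atoms: acetic anhydride, CC(=O)OC(C)=O
Why: DMAP-catalysed acetylation of both secondary alcohols installs the benzylic acetate of the target, protects that position from acid, and turns the ring allylic alcohol into a leaving group.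

Step 7
Reactants: 12 (1R,2R)-2-[(1S)-4-acetoxy-1-methoxy-2-(propan-2-yloxy)-3-(prop-2-en-1-yl)cyclobut-2-en-1-yl]-1-(3,4-dimethoxyphenyl)propyl acetate
Product: 13 (1R,2R)-1-(3,4-dimethoxyphenyl)-2-[(1R)-1-methoxy-4-oxo-3-(prop-2-en-1-yl)cyclobut-2-en-1-yl]propyl acetate
Conditions: 0.5 M HCl, THF–H2O, 0 °C
Reagents that add atoms: water, O
Why: Stork–Danheiser transposition: ionisation of the allylic acetate to an isopropoxy-stabilised cyclobutenyl cation, addition of water at the oxygenated carbon and loss of isopropanol should give the transposed enone without touching the quaternary centre.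

Step 8
Reactants: 14 2-chloro-1,1-dimethoxyethane
Product: 16 methoxyethyne, via sodium methoxyacetylide 15 (not isolated)
Conditions: NaNH2 (3 equiv), liquid NH3, −33 °C; then aq NH4Cl, −70 °C; distilled into cold THF
Reagents that add atoms: none
Why: Twofold base-induced elimination (HCl, then methanol) from the chloroacetal is the classical alkoxyacetylene synthesis and gives the acetylide, which is protonated on quench.

Step 9
Reactants: 13 (1R,2R)-1-(3,4-dimethoxyphenyl)-2-[(1R)-1-methoxy-4-oxo-3-(prop-2-en-1-yl)cyclobut-2-en-1-yl]propyl acetate; 16 methoxyethyne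
Product: 17 (1R,2R)-1-(3,4-dimethoxyphenyl)-2-[(1R)-1,2-dimethoxy-4-oxo-5-(prop-2-en-1-yl)cyclohexa-2,5-dien-1-yl]propyl acetate
Conditions: Ni(cod)2 [bis(cycloocta-1,5-diene)nickel] (10 mol %), PPh3 (20 mol %), THF, 0 to 20 °C, 16 (3 equiv) added slowly as a cold solution
Reagents that add atoms: none
Why: Zerovalent nickel should add oxidatively into the strained acyl–C(sp3) bond of 13 (not the acyl–vinyl bond) to give a nickelacyclopentenone, methoxyethyne then inserts into the nickel–acyl bond, and C(sp2)–C(sp3) reductive elimination from the seven-membered nickelacycle releases the dienone and the catalyst. The closest known reactions are the nickel-catalysed cyclobutenone–alkyne [4+2] route to phenols and the nickel-catalysed insertion of alkynes into cyclobutanones to give cyclohexenones; here the fully substituted ring carbon blocks tautomerisation, so the 2,5-dienone is the end product. Ring A closes by two-carbon ring expansion of the cyclobutenone, a metal-templated formal [4+2] whose last bond is the one from the methoxy-bearing sp2 carbon to the quaternary carbon. No stereocentre is created: the quaternary carbon should be carried over with retention, because nickel takes the place of the acyl carbon and is then replaced from the same side by the alkenyl carbon, and the two side-chain centres are not involved. The step needs the orientation CH-to-acyl and C(OMe)-to-quaternary carbon, which the polarised ynol ether should secure, since its nucleophilic β-carbon bonds to the electrophilic acyl carbon and nickel stays on the oxygen-bearing carbon. It also needs the quaternary centre to survive, which the low temperature should secure by keeping the thermal 4π opening of 13 to a planar vinylketene out of play.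

**Compound list**

1 | 3,4-di(propan-2-yloxy)cyclobut-3-ene-1,2-dione (diisopropyl squarate) | CC(C)OC1=C(OC(C)C)C(=O)C1=O | starting material
2 | allylmagnesium bromide | C=CC[Mg]Br | starting material
3 | 4-hydroxy-2,3-di(propan-2-yloxy)-4-(prop-2-en-1-yl)cyclobut-2-en-1-one (racemic, formed as its magnesium alkoxide, not isolated) | CC(C)OC1=C(OC(C)C)C(O)(CC=C)C1=O | intermediate
4 | 3-(propan-2-yloxy)-4-(prop-2-en-1-yl)cyclobut-3-ene-1,2-dione | C=CCC1=C(OC(C)C)C(=O)C1=O | intermediate
5 | 1-(3,4-dimethoxyphenyl)propan-1-one | CCC(=O)c1ccc(OC)c(OC)c1 | starting material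
6 | lithium (Z)-1-(3,4-dimethoxyphenyl)prop-1-en-1-olate (not isolated) | C/C=C(\O[Li])c1ccc(OC)c(OC)c1 | intermediate
7 | [(Z)-1-(3,4-dimethoxyphenyl)prop-1-en-1-yl]oxy(trimethyl)silane | C/C=C(\O[Si](C)(C)C)c1ccc(OC)c(OC)c1 | intermediate
8 | (4R)-4-[(2S)-1-(3,4-dimethoxyphenyl)-1-oxopropan-2-yl]-3-(propan-2-yloxy)-2-(prop-2-en-1-yl)-4-(trimethylsilyloxy)cyclobut-2-en-1-one (not isolated) | C=CCC1=C(OC(C)C)[C@](O[Si](C)(C)C)([C@H](C)C(=O)c2ccc(OC)c(OC)c2)C1=O | intermediate
9 | (4R)-4-[(2S)-1-(3,4-dimethoxyphenyl)-1-oxopropan-2-yl]-4-hydroxy-3-(propan-2-yloxy)-2-(prop-2-en-1-yl)cyclobut-2-en-1-one | C=CCC1=C(OC(C)C)[C@](O)([C@H](C)C(=O)c2ccc(OC)c(OC)c2)C1=O | intermediate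
10 | (4R)-4-[(2S)-1-(3,4-dimethoxyphenyl)-1-oxopropan-2-yl]-4-methoxy-3-(propan-2-yloxy)-2-(prop-2-en-1-yl)cyclobut-2-en-1-one | C=CCC1=C(OC(C)C)[C@](OC)([C@H](C)C(=O)c2ccc(OC)c(OC)c2)C1=O | intermediate
11 | (4S)-4-[(1R,2R)-1-(3,4-dimethoxyphenyl)-1-hydroxypropan-2-yl]-4-methoxy-3-(propan-2-yloxy)-2-(prop-2-en-1-yl)cyclobut-2-en-1-ol, both C1 epimers | C=CCC1=C(OC(C)C)[C@](OC)([C@H](C)[C@@H](O)c2ccc(OC)c(OC)c2)C1O | intermediate
12 | (1R,2R)-2-[(1S)-4-acetoxy-1-methoxy-2-(propan-2-yloxy)-3-(prop-2-en-1-yl)cyclobut-2-en-1-yl]-1-(3,4-dimethoxyphenyl)propyl acetate, both ring C4 epimers | C=CCC1=C(OC(C)C)[C@](OC)([C@H](C)[C@@H](OC(C)=O)c2ccc(OC)c(OC)c2)C1OC(C)=O | intermediate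
13 | (1R,2R)-1-(3,4-dimethoxyphenyl)-2-[(1R)-1-methoxy-4-oxo-3-(prop-2-en-1-yl)cyclobut-2-en-1-yl]propyl acetate | C=CCC1=C[C@@](OC)([C@H](C)[C@@H](OC(C)=O)c2ccc(OC)c(OC)c2)C1=O | intermediate
14 | 2-chloro-1,1-dimethoxyethane | COC(CCl)OC | starting material
15 | sodium methoxyacetylide (not isolated) | COC#C[Na] | intermediate
16 | methoxyethyne (methoxyacetylene) | COC#C | intermediate
17 | (1R,2R)-1-(3,4-dimethoxyphenyl)-2-[(1R)-1,2-dimethoxy-4-oxo-5-(prop-2-en-1-yl)cyclohexa-2,5-dien-1-yl]propyl acetate | C=CCC1=C[C@@](OC)([C@H](C)[C@@H](OC(C)=O)c2ccc(OC)c(OC)c2)C(OC)=CC1=O | target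

**Step count.** Total: 9 steps. Longest linear sequence: 7 steps (1 to 17 through steps 1, 3, 4, 5, 6, 7 and 9). Steps 2 and 8 are side branches.

**Steps most likely to fail**

Step 9 (key step). The alkyne may insert with the opposite orientation. The alkylnickel at the quaternary carbon may undergo β-hydride elimination toward the side-chain CH. Configuration may leak through ring opening to a nickel-bound vinylketene. The ynol ether may oligomerise on nickel. Fallback, from 13 and 16 back to 17, by an anionic electrocyclic ring expansion: 16 is hydrostannylated (Bu3SnH, AIBN, 60 °C) to tributyl[(Z)-2-methoxyethenyl]stannane F1. Tin–lithium exchange (n-BuLi, THF, −78 °C) gives (Z)-2-methoxyethenyllithium F2, which is added to 13 at −100 °C, where the strained ketone should react faster than the acetate. On warming, the cyclobutenolate should open (4π, conrotatory) and reclose (6π) to (1R,2R)-1-(3,4-dimethoxyphenyl)-2-[(1R)-1,6-dimethoxy-4-oxo-3-(prop-2-en-1-yl)cyclohex-2-en-1-yl]propyl acetate F3, with the same two ring bonds formed. IBX (DMSO, 65 °C) should then dehydrogenate the CH2–CH(OMe) edge of F3 to give 17. In this cascade the quaternary carbon passes through a planar triene, so its configuration would have to be checked and any epimer removed by chromatography.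

Step 3. The splayed carbonyls of the cyclobutenedione may bind copper with one point only, which would give a poorly organised transition state (low facial and syn/anti selectivity), and conjugate addition at the alkoxy-bearing carbon may compete. Fallback, from 5 and 4 back to 9, with a stoichiometric auxiliary on the nucleophile: 5 is condensed with (2S)-2-(methoxymethyl)pyrrolidin-1-amine to the SAMP hydrazone F4. Deprotonation (LiN(i-Pr)2, THF, 0 °C) and addition of the azaenolate to 4 at −100 °C should give the β-hydroxy hydrazone F5, with the methyl-bearing carbon set by the auxiliary and carbinol epimers separated if needed. Two-phase cleavage with aqueous oxalic acid should return 9 and the auxiliary.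

Step 4. The hindered tertiary α-ketol may etherify slowly, and retro-aldol cleavage may take over. Fallback, from 9 back to 13, by moving the methylation behind the removal of the ketone: 9 is reduced first (Zn(BH4)2, Et2O; chelation through the free β-hydroxyl, same syn sense) to (4S)-4-[(1R,2R)-1-(3,4-dimethoxyphenyl)-1-hydroxypropan-2-yl]-3-(propan-2-yloxy)-2-(prop-2-en-1-yl)cyclobut-2-ene-1,4-diol F6. The two secondary hydroxyls are acetylated (Ac2O, pyridine) to the diacetate F7. Dilute HCl transposes the ring as in step 7 to (1R,2R)-1-(3,4-dimethoxyphenyl)-2-[(1R)-1-hydroxy-4-oxo-3-(prop-2-en-1-yl)cyclobut-2-en-1-yl]propyl acetate F8. The tertiary alcohol of F8, which can no longer undergo retro-aldol cleavage, is methylated (MeOTf, 2,6-di-tert-butyl-4-methylpyridine, CH2Cl2) to give 13.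

Further compounds
F1 | step 9 | tributyl[(Z)-2-methoxyethenyl]stannane | CO/C=C\[Sn](CCCC)(CCCC)CCCC
F2 | step 9 | (Z)-2-methoxyethenyllithium | CO/C=C\[Li]
F3 | step 9 | (1R,2R)-1-(3,4-dimethoxyphenyl)-2-[(1R)-1,6-dimethoxy-4-oxo-3-(prop-2-en-1-yl)cyclohex-2-en-1-yl]propyl acetate, C6 epimers | C=CCC1=C[C@@](OC)([C@H](C)[C@@H](OC(C)=O)c2ccc(OC)c(OC)c2)C(OC)CC1=O
F4 | step 3 | SAMP hydrazone of 1-(3,4-dimethoxyphenyl)propan-1-one | CCC(=NN1CCC[C@H]1COC)c1ccc(OC)c(OC)c1
F5 | step 3 | SAMP hydrazone of 9 | C=CCC1=C(OC(C)C)[C@](O)([C@H](C)C(=NN2CCC[C@H]2COC)c2ccc(OC)c(OC)c2)C1=O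
F6 | step 4 | (4S)-4-[(1R,2R)-1-(3,4-dimethoxyphenyl)-1-hydroxypropan-2-yl]-3-(propan-2-yloxy)-2-(prop-2-en-1-yl)cyclobut-2-ene-1,4-diol, C1 epimers | C=CCC1=C(OC(C)C)[C@](O)([C@H](C)[C@@H](O)c2ccc(OC)c(OC)c2)C1O
F7 | step 4 | (1R,2R)-2-[(1S)-4-acetoxy-1-hydroxy-2-(propan-2-yloxy)-3-(prop-2-en-1-yl)cyclobut-2-en-1-yl]-1-(3,4-dimethoxyphenyl)propyl acetate, ring C4 epimers | C=CCC1=C(OC(C)C)[C@](O)([C@H](C)[C@@H](OC(C)=O)c2ccc(OC)c(OC)c2)C1OC(C)=O
F8 | step 4 | (1R,2R)-1-(3,4-dimethoxyphenyl)-2-[(1R)-1-hydroxy-4-oxo-3-(prop-2-en-1-yl)cyclobut-2-en-1-yl]propyl acetate | C=CCC1=C[C@@](O)([C@H](C)[C@@H](OC(C)=O)c2ccc(OC)c(OC)c2)C1=O
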